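Amounts come first: each flask holds a charge of substrate and of partner, and each reading tells how much target stands in it.

| setting | grey | blue | green | amber |
|---|---|---|---|---|
| substrate | 0.300 M | 0.900 M | 0.300 M | 0.600 M |
| partner | 0.900 M | 0.900 M | 2.70 M | 2.70 M |
| time |  |  |  | 9.2 min |

- grey run (time / min: [target] / M): 0.37: 0.0085; 0.58: 0.0083; 0.92: 0.0153; 1.5: 0.0261; 2.3: 0.0350; 3.7: 0.0447; 5.8: 0.0635; 9.2: 0.0700
- blue run (time / min: [target] / M): 0.37: 0.0163; 0.58: 0.0252; 0.92: 0.0416; 1.5: 0.0597; 2.3: 0.0855; 3.7: 0.1237; 5.8: 0.1634; 9.2: 0.1929
- green run (time / min: [target] / M): 0.37: 0.0073; 0.58: 0.0107; 0.92: 0.0172; 1.5: 0.0256; 2.3: 0.0369; 3.7: 0.0530; 5.8: 0.0639; 9.2: 0.0754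

(readings scatter by 0.002 M)

- order of the initial rate in [partner], near the charge of the grey run, the rate being that where two percent of its substrate are target
- order of the initial rate in [substrate], near the charge of the grey run, the rate being that where two percent of its substrate are target (one fixed amount of target, the same in the runs compared)
- target in the amber run at 9.2 min, as a share of the substrate charged

- Overall: substrate + partner -> target.
- Constant volume, constant temperature.
- A reading of a species includes what of it is bound.
- "The second partner" is partner.
- An order is taken over about fifteen percent of the charge, up and down.

Early rates are read as c(target) over time in the grey run at 0.92 min, 0.0166 M/min, and at the same time in the blue run, 0.0452 M/min, and in the green run, 0.0187 M/min; each carries the scatter of one reading. The green run, with c(partner) at 2.70 M against the 0.900 M of the grey run, reads 1.13 times the grey rate, an average order of 0.107. The blue run, with c(substrate) at 0.900 M against the 0.300 M of the grey run, reads 2.72 times the grey rate, an average order of 0.912. This reckoning commits to these averages for the orders.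

The givens fold into a turnover count: early rate times 9.2 min, divided by c(substrate) charged, which counts the charges turned over at the early pace. It reads 0.510 in grey, 0.462 in blue and 0.573 in green.

Is that number enough? The share of the charge present as target at 9.2 min, divided by the count, gives 0.458 in grey, 0.464 in blue and 0.438 in green. The ratio barely moves, so the count carries the outcome, given this one extra factor.

In the amber flask, substrate is the limiting reagent. Going from the grey charge of substrate to the blue one moved the count from 0.510 to 0.462, and the amber flask keeps the partner charge of the green flask, with 4.50 partner per substrate. This reckoning therefore carries the green count over as the amber turnover count, 0.573. With the geometric mean 0.448 of the grey and green ratios, the amber share is reckoned at 25.7 %.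

The forecast gives 0.1, 0.9 and 23 %, the share lying below this reckoning, with the words “Amber should be green scaled”.

The flask gives 0.12, 1.0 and 25.0 %.

    substrate + partner → target (1.140 /M/min)
    substrate + partner → side product (1.098 /M/min)
    substrate + partner ⇌ idle substrate-reagent adduct, settled at all times (17.10 /M)
    target → decomposed product (0.06480 /min)

Amber's share over its count is 0.436, close to the 0.448 of its neighbours. That ratio sits well below one partly because target passes into decomposed product. The amber run without that step holds 35.2 %, so its ratio rises to 0.613. That step is not the reason for the low order in partner, which stays at 0.12 without it.

(The earlier runs and the new flask were generated by integration for substances that don't exist.)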